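**Retrosynthetic overview**

1. The strategy rests on the 1,2-dioxane ring O1–O2–C3–C4–C5–C6, the only ring of the target. Its C3–C4 unit with the 4-methyl group is propanal, its C5–C6 unit with the 6-methyl group and the C7 side chain is a 1,1-disubstituted alkene, and O1–O2 is molecular oxygen.
2. The C3–CH2CO2H bond is cut last: a peroxycarbenium ion from the 3-acetoxy-1,2-dioxane takes up a silyl ketene thioacetal, and the thioester is hydrolysed to the acid.
3. The ring is closed in one operation from propanal 12, alkene 11 and O2 13 under SOMO aminocatalysis (bonds C4–C5, C6–O1, O2–C3), giving 1,2-dioxan-3-ol 16.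
4. Alkene 11 comes from (R)-citronellal (source of the side-chain stereocentre C8) by methyl ketone formation, ozonolysis, Wittig extension with the 5-phenylpentyl ylide, hydrogenation and methylenation.
5. Stereocontrol: C8 from the chiral pool, C4 from the imidazolidinone catalyst, C3 from axial attack on the peroxycarbenium ion; C6 is not controlled and its epimers are separated.

Key step: step 8

Remark on the chemistry: C6 is expected to form as both epimers in step 8; compounds 15, 16, 17 and 20 are written as the 6R isomers and travel with their 6S epimers until the chromatographic separation at the end of step 11.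

Remark on the chemistry: the aminocatalyst is (2R,5R)-5-benzyl-2-tert-butyl-3-methylimidazolidin-4-one, SMILES N1[C@H](Cc2ccccc2)C(=O)N(C)[C@@H]1C(C)(C)C, used as its trifluoroacetate. This enantiomer is chosen from the facial model given in step 8.

**Route**

Step 1
Reactants: 1 (5-bromopentyl)benzene
Product: 2 triphenyl(5-phenylpentyl)phosphonium bromide
Conditions: PPh3, MeCN, reflux
Reagents that add atoms: triphenylphosphine, c1ccc(cc1)P(c1ccccc1)c1ccccc1
Why: SN2 quaternisation of triphenylphosphine by an unhindered primary bromide gives the salt needed for the Wittig chain extension.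

Step 2
Reactants: 3 (R)-citronellal
Product: 4 (4R)-4,8-dimethylnon-7-en-2-ol (mixture of C2 epimers)
Conditions: MeMgBr, Et2O, −78 → 0 °C; aq. NH4Cl
Reagents that add atoms: methylmagnesium bromide, C[Mg]Br
Why: Grignard 1,2-addition to the aldehyde leaves the β-stereocentre untouched, and the new carbinol centre is removed again in step 3.

Step 3
Reactants: 4 (4R)-4,8-dimethylnon-7-en-2-ol
Product: 5 (4R)-4,8-dimethylnon-7-en-2-one
Conditions: Dess–Martin periodinane, NaHCO3, CH2Cl2, 0 °C → rt
Reagents that add atoms: none
Why: Dess–Martin oxidation of a secondary alcohol under buffered neutral conditions should spare the trisubstituted alkene and the stereocentre, which is β to the new carbonyl and cannot epimerise.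

Step 4
Reactants: 5 (4R)-4,8-dimethylnon-7-en-2-one
Product: 7 (4R)-4-methyl-6-oxoheptanal, via secondary ozonide 6 (not isolated)
Conditions: O3, CH2Cl2, −78 °C; then Me2S, −78 °C → rt
Reagents that add atoms: ozone, [O-][O+]=O
Why: Ozonolysis (Criegee mechanism) of the electron-rich trisubstituted alkene followed by reductive work-up should unmask the aldehyde while the ketone stays inert.

Step 5
Reactants: 7 (4R)-4-methyl-6-oxoheptanal; 2 triphenyl(5-phenylpentyl)phosphonium bromide
Product: 9 (4R,7Z)-4-methyl-12-phenyldodec-7-en-2-one, via phosphonium ylide 8 (not isolated)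
Conditions: 2, NaHMDS, THF, 0 °C; then 7, −78 °C → rt
Reagents that add atoms: none
Why: In this Wittig olefination the non-stabilised ylide should react with the aldehyde far faster than with the methyl ketone at −78 °C, and the alkene geometry does not matter because step 6 saturates it.

Step 6
Reactants: 9 (4R,7Z)-4-methyl-12-phenyldodec-7-en-2-one
Product: 10 (4R)-4-methyl-12-phenyldodecan-2-one
Conditions: H2 (1 atm), Pd/C, EtOAc, rt
Reagents that add atoms: none
Why: Heterogeneous hydrogenation of a disubstituted alkene at 1 atm should leave the ketone and the phenyl ring unchanged.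

Step 7
Reactants: 10 (4R)-4-methyl-12-phenyldodecan-2-one
Product: 11 (4R)-2,4-dimethyl-12-phenyldodec-1-ene
Conditions: Ph3PCH3Br, KOtBu, THF, 0 °C → rt
Reagents that add atoms: methyltriphenylphosphonium bromide, C[P+](c1ccccc1)(c1ccccc1)c1ccccc1.[Br-]
Why: Wittig methylenation of an unhindered methyl ketone gives the 1,1-disubstituted alkene, and the stereocentre is β to the carbonyl and so is not at risk.

Step 8
Reactants: 11 (4R)-2,4-dimethyl-12-phenyldodec-1-ene; 12 propanal; 13 dioxygen
Product: 16 (4S,6R)-4,6-dimethyl-6-[(2R)-2-methyl-10-phenyldecyl]-1,2-dioxan-3-ol (anomeric mixture; formed together with its 6S epimer), via enamine 14 (not isolated), via dioxanyl aminal 15 (not isolated)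
Conditions: (2R,5R)-5-benzyl-2-tert-butyl-3-methylimidazolidin-4-one·CF3CO2H (20 mol%), (NH4)2Ce(NO3)6 (0.3 equiv, portionwise, as initiator), NaHCO3, H2O (2 equiv), DME, O2 (1 atm), −20 °C; 12 (3 equiv) added slowly
Reagents that add atoms: water, O (supplies the C3 hydroxyl oxygen when 15 is hydrolysed; the carbonyl oxygen of 12 leaves as water on enamine formation)
Why: Proposed new method: propanal 12 condenses with the imidazolidinone to (E)-enamine 14, which the tetravalent cerium salt oxidises by one electron to a 3π-electron radical cation; this electrophilic radical adds to the CH2 terminus of 11 (C4–C5), the tertiary C6 radical captures O2 (C6–O1), and the peroxyl radical is reduced by a further enamine molecule, which carries a chain and lets the cerium salt act as initiator in an overall redox-neutral reaction. The closest known reaction types are the Mn(OAc)3- and (NH4)2Ce(NO3)6-mediated aerobic [2+2+2] annulations of 1,3-dicarbonyl compounds with alkenes to 1,2-dioxan-3-ols and the enantioselective SOMO-activated α-alkylation of aldehydes with olefins; their combination with oxygen capture has not been shown. The 1,2-dioxane ring closes by ionic 6-exo-trig attack of the peroxide oxygen on the iminium carbon (O2–C3) to give aminal 15, whose hydrolysis releases the catalyst and hemiperoxyacetal 16. C4 is set by the catalyst: the radical cation lies away from the tert-butyl group and the benzyl group covers its Si face, so the alkene should add to the Re face of the α-carbon and give 4S, whereas C6 arises from an acyclic tertiary radical without control and C3 is an equilibrating anomeric centre. The step needs alkene addition to outrun direct O2 capture by the radical cation and needs attack at the alkene terminus; the 1,1-disubstituted alkene secures the regiochemistry and gives a tertiary radical that O2 should trap faster than cerium can oxidise it, while slow addition of excess propanal to concentrated alkene places unproductive oxygenation on the cheap component. The α-branched product, held as a cyclic hemiperoxyacetal, should no longer condense readily with the hindered catalyst, which protects C4 from epimerisation.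

Step 9
Reactants: 16 (4S,6R)-4,6-dimethyl-6-[(2R)-2-methyl-10-phenyldecyl]-1,2-dioxan-3-ol
Product: 17 (4S,6R)-4,6-dimethyl-6-[(2R)-2-methyl-10-phenyldecyl]-1,2-dioxan-3-yl acetate (anomeric mixture)
Conditions: Ac2O, pyridine, DMAP (cat.), CH2Cl2, 0 °C
Reagents that add atoms: acetic anhydride, CC(=O)OC(C)=O
Why: O-acylation of the hemiperoxyacetal hydroxyl under weakly basic conditions turns C3 into an ionisable centre while the dialkyl peroxide bond stays intact.

Step 10
Reactants: 18 S-ethyl ethanethioate
Product: 19 tert-butyl{[1-(ethylsulfanyl)ethenyl]oxy}dimethylsilane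
Conditions: LDA, THF, −78 °C; then TBSCl, DMPU, −78 °C → rt
Reagents that add atoms: tert-butyldimethylsilyl chloride, CC(C)(C)[Si](C)(C)Cl
Why: Kinetic enolisation of the thioester and O-silylation of the lithium enolate give the silyl ketene thioacetal.

Step 11
Reactants: 17 (4S,6R)-4,6-dimethyl-6-[(2R)-2-methyl-10-phenyldecyl]-1,2-dioxan-3-yl acetate; 19 tert-butyl{[1-(ethylsulfanyl)ethenyl]oxy}dimethylsilane
Product: 20 S-ethyl 2-[(3S,4S,6R)-4,6-dimethyl-6-[(2R)-2-methyl-10-phenyldecyl]-1,2-dioxan-3-yl]ethanethioate
Conditions: SnCl4 (1.1 equiv), CH2Cl2, −78 °C; aq. NaHCO3; then chromatographic separation of the C6 epimers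
Reagents that add atoms: none
Why: In this Mukaiyama-type addition SnCl4 ionises the anomeric acetate to a peroxycarbenium ion (C3=O2) whose half-chair holds the 4-methyl group pseudo-equatorial (the other half-chair would place it syn-diaxial to a C6 alkyl group), so chair-like axial attack anti to the axial C4–H, as in axial C-glycosylation of pyranosyl cations, should set C3 as 3S with the new chain cis to the 4-methyl group.

Step 12
Reactants: 20 S-ethyl 2-[(3S,4S,6R)-4,6-dimethyl-6-[(2R)-2-methyl-10-phenyldecyl]-1,2-dioxan-3-yl]ethanethioate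
Product: 21 2-[(3S,4S,6R)-4,6-dimethyl-6-[(2R)-2-methyl-10-phenyldecyl]-1,2-dioxan-3-yl]acetic acid
Conditions: AgOCOCF3, THF/H2O (4:1), rt
Reagents that add atoms: water, O
Why: Thiophilic activation of the thioester by monovalent silver allows acyl substitution by water without base, which avoids enolate formation and β-elimination of the peroxide.

**Compound list**

1 | (5-bromopentyl)benzene | BrCCCCCc1ccccc1 | starting material
2 | triphenyl(5-phenylpentyl)phosphonium bromide | [Br-].c1ccc(CCCCC[P+](c2ccccc2)(c2ccccc2)c2ccccc2)cc1 | intermediate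
3 | (R)-citronellal | C[C@H](CCC=C(C)C)CC=O | starting material
4 | (4R)-4,8-dimethylnon-7-en-2-ol (C2 epimers) | C[C@H](CCC=C(C)C)CC(C)O | intermediate
5 | (4R)-4,8-dimethylnon-7-en-2-one | C[C@H](CCC=C(C)C)CC(C)=O | intermediate
6 | (4R)-6-(5,5-dimethyl-1,2,4-trioxolan-3-yl)-4-methylhexan-2-one (secondary ozonide) | C[C@H](CCC1OOC(C)(C)O1)CC(C)=O | intermediate
7 | (4R)-4-methyl-6-oxoheptanal | C[C@H](CCC=O)CC(C)=O | intermediate
8 | triphenyl(5-phenylpentylidene)-λ5-phosphane | C(CCCCc1ccccc1)=P(c1ccccc1)(c1ccccc1)c1ccccc1 | intermediate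
9 | (4R,7Z)-4-methyl-12-phenyldodec-7-en-2-one | CC(=O)C[C@H](C)CC/C=C\CCCCc1ccccc1 | intermediate
10 | (4R)-4-methyl-12-phenyldodecan-2-one | CC(=O)C[C@H](C)CCCCCCCCc1ccccc1 | intermediate
11 | (4R)-2,4-dimethyl-12-phenyldodec-1-ene | C=C(C)C[C@H](C)CCCCCCCCc1ccccc1 | intermediate
12 | propanal | CCC=O | starting material
13 | dioxygen | O=O | starting material
14 | (2R,5R)-5-benzyl-2-tert-butyl-3-methyl-1-[(1E)-prop-1-en-1-yl]imidazolidin-4-one | C/C=C/N1[C@H](Cc2ccccc2)C(=O)N(C)[C@@H]1C(C)(C)C | intermediate
15 | (2R,5R)-5-benzyl-2-tert-butyl-1-{(4S,6R)-4,6-dimethyl-6-[(2R)-2-methyl-10-phenyldecyl]-1,2-dioxan-3-yl}-3-methylimidazolidin-4-one | C[C@H](CCCCCCCCc1ccccc1)C[C@]1(C)C[C@H](C)C(N2[C@H](Cc3ccccc3)C(=O)N(C)[C@@H]2C(C)(C)C)OO1 | intermediate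
16 | (4S,6R)-4,6-dimethyl-6-[(2R)-2-methyl-10-phenyldecyl]-1,2-dioxan-3-ol (anomeric mixture) | C[C@H](CCCCCCCCc1ccccc1)C[C@]1(C)C[C@H](C)C(O)OO1 | intermediate
17 | (4S,6R)-4,6-dimethyl-6-[(2R)-2-methyl-10-phenyldecyl]-1,2-dioxan-3-yl acetate (anomeric mixture) | C[C@H](CCCCCCCCc1ccccc1)C[C@]1(C)C[C@H](C)C(OC(C)=O)OO1 | intermediate
18 | S-ethyl ethanethioate | CC(=O)SCC | starting material
19 | tert-butyl{[1-(ethylsulfanyl)ethenyl]oxy}dimethylsilane | C=C(SCC)O[Si](C)(C)C(C)(C)C | intermediate
20 | S-ethyl 2-[(3S,4S,6R)-4,6-dimethyl-6-[(2R)-2-methyl-10-phenyldecyl]-1,2-dioxan-3-yl]ethanethioate | C[C@H](CCCCCCCCc1ccccc1)C[C@]1(C)C[C@H](C)[C@H](CC(=O)SCC)OO1 | intermediate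
21 | 2-[(3S,4S,6R)-4,6-dimethyl-6-[(2R)-2-methyl-10-phenyldecyl]-1,2-dioxan-3-yl]acetic acid | C[C@H](CCCCCCCCc1ccccc1)C[C@]1(C)C[C@H](C)[C@H](CC(=O)O)OO1 | target

**Step count**

Total: 12 steps. Longest linear sequence: 10 steps, from (R)-citronellal 3 through steps 2–9, 11 and 12.

**Steps most likely to fail**

Step 8 (proposed new method). Three processes may defeat it:
- direct capture of O2 by the enamine radical cation, leading to α-oxygenation and cleavage of propanal;
- radical-chain autoxidation of propanal to acylperoxyl species that epoxidise the alkene;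
- weak facial discrimination at C4.

The fallback uses known reactions, sets out from ketone 10 and returns to the route at 16, with C4 taken from the chiral pool:
- Commercial (R)-3-bromo-2-methylpropan-1-ol (BrC[C@H](C)CO) is heated with PPh3 to give [(2R)-3-hydroxy-2-methylpropyl]triphenylphosphonium bromide F1.
- Double deprotonation (n-BuLi, 2 equiv, THF) and Wittig reaction with 10 should give (2S,6R)-2,4,6-trimethyl-14-phenyltetradec-3-en-1-ol F2; its alkene geometry is irrelevant.
- Isayama–Mukaiyama hydroperoxysilylation (Co(thd)2, that is cobalt bis(2,2,6,6-tetramethylheptane-3,5-dionate), O2, Et3SiH, ClCH2CH2Cl, rt) places the peroxide at the tertiary carbon and gives (2S,6R)-2,4,6-trimethyl-14-phenyl-4-(triethylsilylperoxy)tetradecan-1-ol F3.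
- Dess–Martin oxidation gives (2S,6R)-2,4,6-trimethyl-14-phenyl-4-(triethylsilylperoxy)tetradecanal F4.
- HF·pyridine in THF removes the silyl group, and the γ-hydroperoxy aldehyde should close spontaneously to hemiperoxyacetal 16, again as a mixture of C6 epimers.

Step 11. The Lewis acid may trigger heterolysis of the O–O bond and fragmentation of the ring, and the facial bias at C3 may be too weak, so that the chain ends up trans to the 4-methyl group. The fallback sets out from 16 and returns at the target 21, forming the O2–C3 bond by conjugate addition instead of substitution: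
- 16 is treated with methyl (triphenylphosphoranylidene)acetate (toluene, rt), which should intercept the open-chain γ-hydroperoxy aldehyde tautomer as methyl (2E,4S,6R,8R)-6-hydroperoxy-4,6,8-trimethyl-16-phenylhexadec-2-enoate F5.
- Et2NH in CF3CH2OH should then close the ring by intramolecular oxa-Michael addition of the hydroperoxide, giving methyl 2-[(3S,4S,6R)-4,6-dimethyl-6-[(2R)-2-methyl-10-phenyldecyl]-1,2-dioxan-3-yl]acetate F6 after chromatographic removal of the C3 and C6 epimers.
- LiOH in THF/H2O at 0 °C gives 21.

Step 12. Enolisation of the thioester or carboxylate followed by β-elimination of the peroxide (retro-oxa-Michael ring opening), or reduction of the O–O bond by liberated thiolate, may consume the product. The fallback sets out from acetate 17 and returns at 21, reaching the acid by oxidation instead of acyl substitution: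
- Hosomi–Sakurai allylation of 17 (allyltrimethylsilane, SnCl4, CH2Cl2, −78 °C) should give (3S,4S,6R)-4,6-dimethyl-6-[(2R)-2-methyl-10-phenyldecyl]-3-(prop-2-en-1-yl)-1,2-dioxane F7 by the same axial attack; the C6 epimers are separated here.
- Ozonolysis (O3, CH2Cl2, −78 °C; then Me2S) gives 2-[(3S,4S,6R)-4,6-dimethyl-6-[(2R)-2-methyl-10-phenyldecyl]-1,2-dioxan-3-yl]acetaldehyde F8.
- Pinnick oxidation (NaClO2, NaH2PO4, 2-methylbut-2-ene, t-BuOH/H2O) gives 21.

**Further compounds**

F1 | step 8 | [(2R)-3-hydroxy-2-methylpropyl]triphenylphosphonium bromide | OC[C@@H](C)C[P+](c1ccccc1)(c1ccccc1)c1ccccc1.[Br-]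
F2 | step 8 | (2S,6R)-2,4,6-trimethyl-14-phenyltetradec-3-en-1-ol (E/Z mixture) | OC[C@@H](C)C=C(C)C[C@H](C)CCCCCCCCc1ccccc1
F3 | step 8 | (2S,6R)-2,4,6-trimethyl-14-phenyl-4-(triethylsilylperoxy)tetradecan-1-ol (C4 epimers) | OC[C@@H](C)CC(C)(OO[Si](CC)(CC)CC)C[C@H](C)CCCCCCCCc1ccccc1
F4 | step 8 | (2S,6R)-2,4,6-trimethyl-14-phenyl-4-(triethylsilylperoxy)tetradecanal (C4 epimers) | O=C[C@@H](C)CC(C)(OO[Si](CC)(CC)CC)C[C@H](C)CCCCCCCCc1ccccc1
F5 | step 11 | methyl (2E,4S,6R,8R)-6-hydroperoxy-4,6,8-trimethyl-16-phenylhexadec-2-enoate | C[C@H](CCCCCCCCc1ccccc1)C[C@](OO)(C)C[C@H](C)/C=C/C(=O)OC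
F6 | step 11 | methyl 2-[(3S,4S,6R)-4,6-dimethyl-6-[(2R)-2-methyl-10-phenyldecyl]-1,2-dioxan-3-yl]acetate | C[C@H](CCCCCCCCc1ccccc1)C[C@]1(C)C[C@H](C)[C@H](CC(=O)OC)OO1
F7 | step 12 | (3S,4S,6R)-4,6-dimethyl-6-[(2R)-2-methyl-10-phenyldecyl]-3-(prop-2-en-1-yl)-1,2-dioxane | C[C@H](CCCCCCCCc1ccccc1)C[C@]1(C)C[C@H](C)[C@H](CC=C)OO1
F8 | step 12 | 2-[(3S,4S,6R)-4,6-dimethyl-6-[(2R)-2-methyl-10-phenyldecyl]-1,2-dioxan-3-yl]acetaldehyde | C[C@H](CCCCCCCCc1ccccc1)C[C@]1(C)C[C@H](C)[C@H](CC=O)OO1
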